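**Retrosynthetic overview**
1. Target 16 ⇐ (R)-lactol acetate 15 ⇐ racemic hydroxyphthalide 14; the hemiacetal centre is set last by lipase dynamic kinetic resolution and released by acyl–O cleavage.
2. The lactol ring comes from an ortho formyl/ester pair. The formyl carbon is attached by adding formaldehyde N,N-dimethylhydrazone (a formyl anion equivalent) to the electrophilic C–H carbon of a ring B quinone (key C–C bond).
3. The seven-membered depsidone ring is closed by intramolecular Ullmann etherification of a bromo depside; the depside ester comes from O-acylation of a hydroxyquinone.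
4. Ring B quinone ⇐ methyl 2,4-dihydroxy-3-methylbenzoate; ring A bromo acid ⇐ 4,5-dimethoxy-2-methylbenzaldehyde.
5. Ring order: dioxepinone (seven-membered) first, hydroxyphthalide (five-membered lactol) last.

**Assumptions:** The target lactol carbon is R (CIP, from the SMILES). It is a hemiacetal that can racemise through its ring-opened formyl acid, so it is fixed in step 9 and released in step 10 under neutral, anhydrous, cold conditions, and the product must be kept that way. Compounds 1, 6 and 8 are taken as catalogue chemicals (8 is also made from formaldehyde and 1,1-dimethylhydrazine).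

**Step 1**
Reactants: 1 4,5-dimethoxy-2-methylbenzaldehyde
Product: 2 5-hydroxy-4-methoxy-2-methylbenzaldehyde
Conditions: DL-methionine (1.2 equiv), conc. H2SO4, 60 °C
Reagents that add atoms: none
Why: In sulfuric acid the O-protonated aldehyde deactivates the para methoxy oxygen, so the meta methoxy group is protonated and demethylated by methionine sulfur (acid-mediated regioselective aryl methyl ether cleavage, SN2 at methyl).

**Step 2**
Reactants: 2 5-hydroxy-4-methoxy-2-methylbenzaldehyde
Product: 3 2-bromo-3-hydroxy-4-methoxy-6-methylbenzaldehyde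
Conditions: Br2 (1.05 equiv), NaOAc, AcOH, 20 °C
Reagents that add atoms: bromine, BrBr
Why: Electrophilic aromatic bromination goes ortho to the free phenol (its para position is blocked by methyl), the same regiochemistry as the isovanillin to 2-bromoisovanillin bromination.

**Step 3**
Reactants: 3 2-bromo-3-hydroxy-4-methoxy-6-methylbenzaldehyde
Product: 4 2-bromo-4-methoxy-3-(methoxymethoxy)-6-methylbenzaldehyde
Conditions: MOMCl, i-Pr2NEt, CH2Cl2, 0 °C to rt
Reagents that add atoms: chloromethyl methyl ether, COCCl
Why: O-alkylation of the phenol (MOM protection) gives an acetal that survives oxidation, acylation and hot carbonate and falls off in the acid step 8 at no extra step.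

**Step 4**
Reactants: 4 2-bromo-4-methoxy-3-(methoxymethoxy)-6-methylbenzaldehyde
Product: 5 2-bromo-4-methoxy-3-(methoxymethoxy)-6-methylbenzoic acid
Conditions: NaClO2, NaH2PO4, 2-methyl-2-butene, t-BuOH/H2O, rt
Reagents that add atoms: sodium chlorite, [Na+].[O-]Cl=O
Why: Pinnick oxidation converts the hindered aldehyde to the acid under buffered conditions that leave the aryl bromide and MOM ether untouched.

**Step 5**
Reactants: 6 methyl 2,4-dihydroxy-3-methylbenzoate
Product: 7 methyl 4-hydroxy-5-methyl-3,6-dioxocyclohexa-1,4-diene-1-carboxylate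
Conditions: K2NO(SO3)2 (Fremy's salt, 2.2 equiv), KH2PO4 buffer, H2O/acetone, 0 °C to rt
Reagents that add atoms: potassium nitrosodisulfonate, [K+].[K+].[O]N(S(=O)(=O)[O-])S(=O)(=O)[O-]
Why: Teuber oxidation of a resorcinol-type phenol oxygenates the only free activated position (C-5) and gives the 2-hydroxy-1,4-benzoquinone tautomer, which has a single OH.

**Step 6 (key step)**
Reactants: 5 2-bromo-4-methoxy-3-(methoxymethoxy)-6-methylbenzoic acid, 7 methyl 4-hydroxy-5-methyl-3,6-dioxocyclohexa-1,4-diene-1-carboxylate, 8 formaldehyde N,N-dimethylhydrazone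
Product: 11 methyl 4-{[2-bromo-4-methoxy-3-(methoxymethoxy)-6-methylbenzoyl]oxy}-2-[(E)-(2,2-dimethylhydrazinylidene)methyl]-3,6-dihydroxy-5-methylbenzoate, via aroyl chloride 9 (not isolated), via acyloxyquinone 10 (not isolated)
Conditions: 5, 1-chloro-N,N,2-trimethylprop-1-en-1-amine (1.0 equiv), CH2Cl2, 0 °C to rt; then 7, Ag2O (0.5 equiv), 4 Å sieves, 0 °C, filter under argon; filtrate added slowly to 8 (2 equiv), CH2Cl2, −40 to 0 °C
Reagents that add atoms: none
Why: Proposed new method: in the O-acyl hydroxyquinone 10 the only unsubstituted ring carbon (C-2) is beta to both the C-6 ketone and the ester, so the neutral aza-enamine carbon of 8 (a formyl anion equivalent) adds there and the adduct tautomerises to the hydroquinone, joining two carbons that are both normally electrophilic and freeing the O-3 phenol for ring closure; the closest known reactions are conjugate additions of formaldehyde dialkylhydrazones to enones and nitroalkenes and of aldehyde dimethylhydrazones to acylquinones, while O-acylation of a hydroxyquinone silver salt by an acid chloride is standard and removes chloride as AgCl.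

**Step 7**
Reactants: 11 methyl 4-{[2-bromo-4-methoxy-3-(methoxymethoxy)-6-methylbenzoyl]oxy}-2-[(E)-(2,2-dimethylhydrazinylidene)methyl]-3,6-dihydroxy-5-methylbenzoate
Product: 12 methyl 6-[(E)-(2,2-dimethylhydrazinylidene)methyl]-8-hydroxy-3-methoxy-4-(methoxymethoxy)-1,9-dimethyl-11-oxo-11H-dibenzo[b,e][1,4]dioxepine-7-carboxylate
Conditions: CuI (20 mol%), N,N-dimethylglycine (40 mol%), Cs2CO3 (2.2 equiv), degassed 1,4-dioxane, 0.01 M, 90 °C
Reagents that add atoms: none
Why: Intramolecular Ullmann diaryl ether synthesis works here because the bromide is activated by its ortho ester carbonyl, only the O-3 phenoxide can reach it (seven-membered ring), and the di-ortho-substituted aroyl ester is shielded against migration to the neighbouring phenoxide.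

**Step 8**
Reactants: 12 methyl 6-[(E)-(2,2-dimethylhydrazinylidene)methyl]-8-hydroxy-3-methoxy-4-(methoxymethoxy)-1,9-dimethyl-11-oxo-11H-dibenzo[b,e][1,4]dioxepine-7-carboxylate
Product: 14 rac-1,4,11-trihydroxy-10-methoxy-5,8-dimethyl-1H,7H-isobenzofuro[4,5-b][1,4]benzodioxepine-3,7-dione, via formyl ester 13 (not isolated)
Conditions: 3 M aq. HCl, THF, 60 °C
Reagents that add atoms: water, O
Why: Aqueous acid hydrolyses the hydrazone to aldehyde 13 and cleaves the MOM acetal, and the aldehyde hydrate then displaces methanol from the neighbouring ester (neighbouring-group-assisted hydrolysis of a 2-formylbenzoate) to give the hydroxyphthalide as the racemate.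

**Step 9**
Reactants: 14 rac-1,4,11-trihydroxy-10-methoxy-5,8-dimethyl-1H,7H-isobenzofuro[4,5-b][1,4]benzodioxepine-3,7-dione
Product: 15 (1R)-1-acetoxy-4,11-dihydroxy-10-methoxy-5,8-dimethyl-1H,7H-isobenzofuro[4,5-b][1,4]benzodioxepine-3,7-dione
Conditions: immobilised Burkholderia cepacia lipase, vinyl acetate (5 equiv), Et3N (5 mol%), toluene, 40 °C
Reagents that add atoms: vinyl acetate, CC(=O)OC=C
Why: This is a lipase-catalysed acylative dynamic kinetic resolution of a lactol (known for hydroxyfuranones and related cyclic hemiacetals), in which ring-chain tautomerism racemises the free lactol while the enzyme acetylates one enantiomer only, expected to be R from its usual secondary-alcohol preference with the aryl side as the large group, and leaves the hindered phenols alone; this step sets the stereocenter.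

**Step 10**
Reactants: 15 (1R)-1-acetoxy-4,11-dihydroxy-10-methoxy-5,8-dimethyl-1H,7H-isobenzofuro[4,5-b][1,4]benzodioxepine-3,7-dione
Product: 16 (1R)-1,4,11-trihydroxy-10-methoxy-5,8-dimethyl-1H,7H-isobenzofuro[4,5-b][1,4]benzodioxepine-3,7-dione
Conditions: immobilised Burkholderia cepacia lipase, 1-butanol (5 equiv), anhydrous MTBE, 0–5 °C; filter, evaporate below 20 °C
Reagents that add atoms: none
Why: Lipase-catalysed transesterification to 1-butanol breaks the acetyl C–O bond and not the stereogenic C–O bond, under neutral base-free anhydrous conditions, so the R configuration is retained, and the enzyme that made the R acetate also accepts it in the reverse direction.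

**Compound list**
1 | 4,5-dimethoxy-2-methylbenzaldehyde | COc1cc(C)c(C=O)cc1OC | starting material
2 | 5-hydroxy-4-methoxy-2-methylbenzaldehyde | COc1cc(C)c(C=O)cc1O | intermediate
3 | 2-bromo-3-hydroxy-4-methoxy-6-methylbenzaldehyde | COc1cc(C)c(C=O)c(Br)c1O | intermediate
4 | 2-bromo-4-methoxy-3-(methoxymethoxy)-6-methylbenzaldehyde | COCOc1c(Br)c(C=O)c(C)cc1OC | intermediate
5 | 2-bromo-4-methoxy-3-(methoxymethoxy)-6-methylbenzoic acid | COCOc1c(Br)c(C(=O)O)c(C)cc1OC | intermediate
6 | methyl 2,4-dihydroxy-3-methylbenzoate | COC(=O)c1ccc(O)c(C)c1O | starting material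
7 | methyl 4-hydroxy-5-methyl-3,6-dioxocyclohexa-1,4-diene-1-carboxylate | COC(=O)C1=CC(=O)C(O)=C(C)C1=O | intermediate
8 | formaldehyde N,N-dimethylhydrazone | C=NN(C)C | starting material
9 | 2-bromo-4-methoxy-3-(methoxymethoxy)-6-methylbenzoyl chloride | COCOc1c(Br)c(C(=O)Cl)c(C)cc1OC | intermediate
10 | methyl 4-{[2-bromo-4-methoxy-3-(methoxymethoxy)-6-methylbenzoyl]oxy}-5-methyl-3,6-dioxocyclohexa-1,4-diene-1-carboxylate | COC(=O)C1=CC(=O)C(OC(=O)c2c(C)cc(OC)c(OCOC)c2Br)=C(C)C1=O | intermediate
11 | methyl 4-{[2-bromo-4-methoxy-3-(methoxymethoxy)-6-methylbenzoyl]oxy}-2-[(E)-(2,2-dimethylhydrazinylidene)methyl]-3,6-dihydroxy-5-methylbenzoate | COC(=O)c1c(O)c(C)c(OC(=O)c2c(C)cc(OC)c(OCOC)c2Br)c(O)c1/C=N/N(C)C | intermediate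
12 | methyl 6-[(E)-(2,2-dimethylhydrazinylidene)methyl]-8-hydroxy-3-methoxy-4-(methoxymethoxy)-1,9-dimethyl-11-oxo-11H-dibenzo[b,e][1,4]dioxepine-7-carboxylate | COc1cc(C)c2c(c1OCOC)Oc1c(/C=N/N(C)C)c(C(=O)OC)c(O)c(C)c1OC2=O | intermediate
13 | methyl 6-formyl-4,8-dihydroxy-3-methoxy-1,9-dimethyl-11-oxo-11H-dibenzo[b,e][1,4]dioxepine-7-carboxylate | COc1cc(C)c2c(c1O)Oc1c(C=O)c(C(=O)OC)c(O)c(C)c1OC2=O | intermediate
14 | rac-1,4,11-trihydroxy-10-methoxy-5,8-dimethyl-1H,7H-isobenzofuro[4,5-b][1,4]benzodioxepine-3,7-dione (racemic lactol) | COc1cc(C)c2c(c1O)Oc1c(c(C)c(O)c3c1C(O)OC3=O)OC2=O | intermediate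
15 | (1R)-1-acetoxy-4,11-dihydroxy-10-methoxy-5,8-dimethyl-1H,7H-isobenzofuro[4,5-b][1,4]benzodioxepine-3,7-dione | COc1cc(C)c2c(c1O)Oc1c(c(C)c(O)c3c1[C@H](OC(C)=O)OC3=O)OC2=O | intermediate
16 | (1R)-1,4,11-trihydroxy-10-methoxy-5,8-dimethyl-1H,7H-isobenzofuro[4,5-b][1,4]benzodioxepine-3,7-dione (CNP0211607.1) | COc1cc(C)c2c(c1O)Oc1c(c(C)c(O)c3c1[C@H](O)OC3=O)OC2=O | target

**Step count:** 10 steps in total. Longest linear sequence: 9 steps (steps 1–4, then 6–10).

**Steps most likely to fail, with fallbacks**

Step 6 (key step). The acyloxyquinone 10 is a vinylogous anhydride and a strong oxidant, so acyl transfer or quinone/hydroquinone redox exchange may compete with the addition. The fallback reverses the order so that the C–C bond is made on the more robust hydroxyquinone and the ester afterwards. It sets out from 7: add 8 directly to 7 (CH2Cl2, 0 °C to rt, argon) to give methyl 2-[(E)-(2,2-dimethylhydrazinylidene)methyl]-3,4,6-trihydroxy-5-methylbenzoate F1. Then acylate F1 with aroyl chloride 9 (made from 5 as in step 6; Et3N, cat. DMAP, CH2Cl2, −20 °C). The O-4 phenol is the only one not held in a hydrogen bond (O-3 is bound to the hydrazone nitrogen, O-6 to the ester carbonyl), so acylation should go there. The fallback comes back to the route at 11.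

Step 7. Hot carbonate may let the aroyl group migrate to the neighbouring phenoxide, or the di-ortho-substituted bromide may be slow to react with monovalent copper. The fallback replaces the substitution at the bromide by an oxidative coupling at room temperature. It sets out from 11: Miyaura borylation (B2pin2, PdCl2(dppf), KOAc, 1,4-dioxane, 80 °C) gives methyl 2-[(E)-(2,2-dimethylhydrazinylidene)methyl]-3,6-dihydroxy-4-{[4-methoxy-3-(methoxymethoxy)-6-methyl-2-(4,4,5,5-tetramethyl-1,3,2-dioxaborolan-2-yl)benzoyl]oxy}-5-methylbenzoate F2. Chan–Lam–Evans ring closure (Cu(OAc)2 1.5 equiv as the divalent copper oxidant, pyridine, 4 Å sieves, CH2Cl2, rt, argon) then forms the diaryl ether. The fallback comes back at 12.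

Step 9. The lipase may not accept, or not discriminate on, this bulky lactol. The fallback replaces asymmetric catalysis by physical resolution with recycling. It sets out from 14: acetylate the lactol oxygen without stereocontrol (vinyl acetate with an unselective lipase such as Candida rugosa lipase, or Ac2O 1.05 equiv, pyridine, −20 °C). Separate the two enantiomeric acetates by preparative chiral SFC. The R acetate is 15, where the fallback comes back to the route. The unwanted (1S)-1-acetoxy-4,11-dihydroxy-10-methoxy-5,8-dimethyl-1H,7H-isobenzofuro[4,5-b][1,4]benzodioxepine-3,7-dione F3 is hydrolysed back to 14 (aq. HCl, THF) and recycled.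

**Further compounds**
F1 | step 6 | methyl 2-[(E)-(2,2-dimethylhydrazinylidene)methyl]-3,4,6-trihydroxy-5-methylbenzoate | COC(=O)c1c(O)c(C)c(O)c(O)c1/C=N/N(C)C
F2 | step 7 | methyl 2-[(E)-(2,2-dimethylhydrazinylidene)methyl]-3,6-dihydroxy-4-{[4-methoxy-3-(methoxymethoxy)-6-methyl-2-(4,4,5,5-tetramethyl-1,3,2-dioxaborolan-2-yl)benzoyl]oxy}-5-methylbenzoate | COC(=O)c1c(O)c(C)c(OC(=O)c2c(C)cc(OC)c(OCOC)c2B3OC(C)(C)C(C)(C)O3)c(O)c1/C=N/N(C)C
F3 | step 9 | (1S)-1-acetoxy-4,11-dihydroxy-10-methoxy-5,8-dimethyl-1H,7H-isobenzofuro[4,5-b][1,4]benzodioxepine-3,7-dione | COc1cc(C)c2c(c1O)Oc1c(c(C)c(O)c3c1[C@@H](OC(C)=O)OC3=O)OC2=O
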